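**Overview**

- **Cuts.** Atom numbers follow ent-kaurane. C17–OH and the C15 ketone go back to the exocyclic C16=C17 alkene. The lactone bond O–C7 is opened and C11–OH removed, which leaves a C11=C12 alkene and C20 as a free carboxyl. The C9–C10 bond is then cut (ester-enolate Claisen transform) into a C12 allylic alcohol carrying rings C and D and a ring-A α-bromo acid. Last, C13–C16 (ring D) and C5–C10/C3–C4 (ring A) are cut.
- **Enabling feature.** C9, a tertiary carbon on the three-carbon bridge of the bicyclo[3.2.1]octane (rings C and D), is bonded to the spiro quaternary C10 of ring A. C10 carries C20, the CH2–O of the δ-lactone, which is a reduced carboxyl carbon. C11, next to C9, carries an oxygen that can be added across a C11=C12 alkene. This is the γ,δ-unsaturated acid left by a [3,3] shift of a C12 allyl ester enolate.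
- **Forward order.** Ring C is the ring of benzoic acid and ring D closes by gold-catalysed 5-exo-dig cyclisation. Ring A arises by Diels–Alder reaction and its γ-lactone by anhydride reduction. The halves are joined at C9–C10, then the δ-lactone closes and ring D is oxidised.
- **Stereochemistry.** C8 comes from an enzymatic desymmetrisation, and C13 follows through the bridge. C4/C5 come from the cis dienophile plus a resolution. C12 (temporary; Luche reduction, then Mitsunobu inversion) relays to C9. C10 forms anti to the C5–C6 bond, C11 by tethered syn hydrosilylation, and C16 by exo-face protonation.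

Key step: step 16

Assumption 1: an Old Yellow Enzyme ene-reductase that reduces the enone arm of dienone 6 leading to the (R)-enone is available.
Assumption 2: the salt of the wanted acid with one enantiomer of 1-phenylethylamine is the less soluble one; that enantiomer is meant in step 12.

**Route**

Step 1
Reactants: 1 benzoic acid; 2 propargyl bromide
Product: 4 1-(prop-2-yn-1-yl)cyclohexa-2,5-diene-1-carboxylic acid, via dilithium dienediolate 3 (not isolated)
Conditions: Li (3.2 equiv), NH3(l)/THF, −78 °C; isoprene; 2 (1.5 equiv), −78 to −33 °C; NH4Cl, then aq. HCl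
Reagents that add atoms: none
Why: Birch reductive alkylation, in which dissolving-metal reduction of benzoate gives the cross-conjugated dienediolate 3 that is alkylated at the carboxyl-bearing carbon to create quaternary C8 (still achiral), the alkyne being spared because excess metal is discharged before the halide is added.

Step 2
Reactants: 4 1-(prop-2-yn-1-yl)cyclohexa-2,5-diene-1-carboxylic acid
Product: 5 methyl 1-(prop-2-yn-1-yl)cyclohexa-2,5-diene-1-carboxylate
Conditions: MeI, K2CO3, DMF, rt
Reagents that add atoms: iodomethane, CI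
Why: Carboxylate O-alkylation (SN2) under conditions too mild to touch the skipped diene or the terminal alkyne.

Step 3
Reactants: 5 methyl 1-(prop-2-yn-1-yl)cyclohexa-2,5-diene-1-carboxylate
Product: 6 methyl 4-oxo-1-(prop-2-yn-1-yl)cyclohexa-2,5-diene-1-carboxylate
Conditions: Rh2(cap)4 [dirhodium tetrakis(caprolactamate), Rh2(C6H10NO)4] (1 mol%), t-BuOOH (70% aq., 5 equiv), K2CO3 (cat.), CH2Cl2, rt
Reagents that add atoms: tert-butyl hydroperoxide, CC(C)(C)OO
Why: Catalytic allylic oxidation by tert-butylperoxyl radicals, which should convert the doubly allylic C12 methylene (by far the weakest C–H bonds) into the cross-conjugated dienone in preference to the propargylic CH2.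

Step 4
Reactants: 6 methyl 4-oxo-1-(prop-2-yn-1-yl)cyclohexa-2,5-diene-1-carboxylate
Product: 7 methyl (1R)-4-oxo-1-(prop-2-yn-1-yl)cyclohex-2-ene-1-carboxylate
Conditions: ene-reductase (chosen by screening to give the (R)-enone), NADP+ (cat.), D-glucose, glucose dehydrogenase, phosphate buffer pH 7, DMSO (5% v/v), 30 °C
Reagents that add atoms: none
Why: Enzymatic desymmetrising conjugate reduction of a prochiral 4,4-disubstituted cyclohexa-2,5-dienone (flavin hydride to the β-carbon, trans protonation at the α-carbon), in which the active site distinguishes the two enantiotopic enone arms and thereby fixes C8 as R, the product enone being a poorer substrate so that over-reduction should be slow.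

Step 5
Reactants: 7 methyl (1R)-4-oxo-1-(prop-2-yn-1-yl)cyclohex-2-ene-1-carboxylate
Product: 8 methyl (1R)-4-[(tert-butyldimethylsilyl)oxy]-1-(prop-2-yn-1-yl)cyclohexa-2,4-diene-1-carboxylate
Conditions: TBSOTf, Et3N, CH2Cl2, 0 °C
Reagents that add atoms: tert-butyldimethylsilyl triflate, CC(C)(C)[Si](C)(C)OS(=O)(=O)C(F)(F)F
Why: Soft enolisation, which is regiospecific because quaternary C8 leaves no γ-hydrogen, so only an α′-proton at C13 can be removed and the 2-silyloxy-1,3-diene results.

Step 6
Reactants: 8 methyl (1R)-4-[(tert-butyldimethylsilyl)oxy]-1-(prop-2-yn-1-yl)cyclohexa-2,4-diene-1-carboxylate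
Product: 9 methyl (1R,5R)-6-methylidene-4-oxobicyclo[3.2.1]oct-2-ene-1-carboxylate
Conditions: Ph3PAuCl (5 mol%), AgBF4 (5 mol%), CH2Cl2/MeOH (10:1), rt to 40 °C
Reagents that add atoms: none
Why: Gold-catalysed carbocyclisation of a silyl enol ether onto an alkyne (Conia-ene type), in which π-activation by cationic monovalent gold triggers 5-exo-dig attack of C13 on the internal alkyne carbon C16, methanol takes the silyl group and protodeauration leaves the exocyclic methylene; the propargyl arm can only bridge cis, so C13 follows from C8.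

Step 7
Reactants: 9 methyl (1R,5R)-6-methylidene-4-oxobicyclo[3.2.1]oct-2-ene-1-carboxylate
Product: 10 methyl (1R,4R,5R)-4-hydroxy-6-methylidenebicyclo[3.2.1]oct-2-ene-1-carboxylate
Conditions: NaBH4, CeCl3·7H2O, MeOH, −78 °C
Reagents that add atoms: none
Why: Luche 1,2-reduction, in which hydride should add to C12 from the face of the one-carbon C14 bridge, away from the C15–C16 bridge and its exocyclic methylene, placing the hydroxyl on the side of the two-carbon bridge (4R).

Step 8
Reactants: 11 citraconic anhydride; 12 methyl (2E)-penta-2,4-dienoate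
Product: 13 methyl rac-(3aS,4S,7aR)-7a-methyl-1,3-dioxo-1,3,3a,4,7,7a-hexahydro-2-benzofuran-4-carboxylate
Conditions: neat (11 in slight excess), BHT (1 mol%), 120 °C, sealed vessel; endo adduct crystallised
Reagents that add atoms: none
Why: Thermal Diels–Alder reaction, in which the unsubstituted diene terminus C3 should bond to the methyl-bearing carbon C4 (larger LUMO coefficient and less crowded quaternary-centre formation), the cis geometry of the anhydride fixes C4 and C5 cis, and the endo/exo result at C10 is irrelevant because C10 later becomes trigonal.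

Step 9
Reactants: 13 methyl rac-(3aS,4S,7aR)-7a-methyl-1,3-dioxo-1,3,3a,4,7,7a-hexahydro-2-benzofuran-4-carboxylate
Product: 15 methyl rac-(3aS,4S,7aR)-7a-methyl-3-oxo-1,3,3a,4,7,7a-hexahydro-2-benzofuran-4-carboxylate, via hydroxy acid 14 (not isolated)
Conditions: NaBH4, THF, 0 °C to rt; then 2 M HCl, rt
Reagents that add atoms: none
Why: Regioselective borohydride reduction of an unsymmetrical cyclic anhydride, which is known to occur at the carbonyl flanked by the more substituted carbon (here C19 next to quaternary C4), followed by acid-promoted γ-lactonisation of hydroxy acid 14, the methyl ester being inert to NaBH4 under these conditions.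

Step 10
Reactants: 15 methyl rac-(3aS,4S,7aR)-7a-methyl-3-oxo-1,3,3a,4,7,7a-hexahydro-2-benzofuran-4-carboxylate
Product: 16 methyl rac-(3aS,4S,7aR)-7a-methyl-3-oxooctahydro-2-benzofuran-4-carboxylate
Conditions: H2 (1 atm), Pd/C (10%), EtOAc, rt
Reagents that add atoms: none
Why: Heterogeneous catalytic hydrogenation of the isolated disubstituted alkene, which creates no stereocentre.

Step 11
Reactants: 16 methyl rac-(3aS,4S,7aR)-7a-methyl-3-oxooctahydro-2-benzofuran-4-carboxylate
Product: 17 rac-(3aS,4S,7aR)-7a-methyl-3-oxooctahydro-2-benzofuran-4-carboxylic acid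
Conditions: 6 M HCl, 1,4-dioxane, 90 °C
Reagents that add atoms: water, O
Why: Acid-catalysed ester hydrolysis, during which the γ-lactone stays closed at equilibrium and C10 is not epimerised, so a single racemic diastereomer enters the resolution.

Step 12
Reactants: 17 rac-(3aS,4S,7aR)-7a-methyl-3-oxooctahydro-2-benzofuran-4-carboxylic acid
Product: 18 1-phenylethanaminium (3aS,4S,7aR)-7a-methyl-3-oxooctahydro-2-benzofuran-4-carboxylate
Conditions: 1-phenylethylamine (1.0 equiv, the enantiomer that crystallises with the wanted acid), EtOAc/EtOH, crystallisation, recrystallised to constant rotation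
Reagents that add atoms: 1-phenylethylamine, CC(N)c1ccccc1
Why: Classical resolution through diastereomeric ammonium salts of different solubility, which fixes the absolute configuration of C4 and C5 (see assumption 2).

Step 13
Reactants: 18 1-phenylethanaminium (3aS,4S,7aR)-7a-methyl-3-oxooctahydro-2-benzofuran-4-carboxylate
Product: 19 (3aS,4S,7aR)-7a-methyl-3-oxooctahydro-2-benzofuran-4-carboxylic acid
Conditions: 1 M HCl, EtOAc, rt
Reagents that add atoms: none
Why: Acid–base liberation of the carboxylic acid from its salt, which touches no stereocentre.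

Step 14
Reactants: 19 (3aS,4S,7aR)-7a-methyl-3-oxooctahydro-2-benzofuran-4-carboxylic acid
Product: 22 (3aS,7aR)-4-bromo-7a-methyl-3-oxooctahydro-2-benzofuran-4-carboxylic acid (both C10 epimers), via acyl chloride 20 (not isolated), via bromo acyl chloride 21 (not isolated)
Conditions: SOCl2, 70 °C; NBS, HBr (48% aq., cat.), 85 °C; then H2O/THF, 0 °C to rt
Reagents that add atoms: N-bromosuccinimide, O=C1CCC(=O)N1Br; water, O
Why: Hell–Volhard–Zelinsky-type α-bromination run through the acyl chloride, in which only the acyl halide enolises so that bromine enters at C10 and not at the lactone α-carbon C5 (the neopentyl C19–O bond also resists opening by halide), both C10 epimers being usable because C10 becomes an enolate carbon.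

Step 15
Reactants: 10 methyl (1R,4R,5R)-4-hydroxy-6-methylidenebicyclo[3.2.1]oct-2-ene-1-carboxylate; 22 (3aS,7aR)-4-bromo-7a-methyl-3-oxooctahydro-2-benzofuran-4-carboxylic acid
Product: 23 methyl (1R,4S,5R)-4-{[(3aS,7aR)-4-bromo-7a-methyl-3-oxooctahydro-2-benzofuran-4-carbonyl]oxy}-6-methylidenebicyclo[3.2.1]oct-2-ene-1-carboxylate
Conditions: PPh3, DIAD, THF, 0 °C to rt (10 and 22 added to the preformed betaine)
Reagents that add atoms: none
Why: Mitsunobu esterification, in which the acidic α-bromo acid (pKa about 3) protonates the betaine and its carboxylate displaces the oxyphosphonium group at C12 by SN2 with inversion, turning the C12–O bond to the face of the C14 bridge (4S), while attack at the far allyl terminus C9 is blocked by quaternary C8.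

Step 16
Reactants: 23 methyl (1R,4S,5R)-4-{[(3aS,7aR)-4-bromo-7a-methyl-3-oxooctahydro-2-benzofuran-4-carbonyl]oxy}-6-methylidenebicyclo[3.2.1]oct-2-ene-1-carboxylate
Product: 27 Claisen acid (7-methyl hydrogen 19-hydroxy-6,7-seco-ent-kaura-11,16-diene-6,7,20-trioate 6,19-lactone), via zinc enolate 24 (not isolated), via silyl ketene acetal 25 (not isolated), via trimethylsilyl ester 26 (not isolated)
Conditions: Zn dust (activated, 4 equiv), TMSCl (4 equiv), THF, 65 °C; then 1 M HCl
Reagents that add atoms: none
Why: Zinc inserts into the tertiary C10–Br bond (Reformatsky) to give zinc enolate 24, which TMSCl traps as silyl ketene acetal 25 without any base, so the acidic C5–H of the lactone is never touched; 25 then undergoes a concerted suprafacial [3,3]-sigmatropic shift across O–C20=C10 and C12–C11=C9 that forms C9–C10, moves the alkene to C11=C12 and releases C20 as silyl ester 26, hydrolysed to the acid on work-up. The closest known reaction type is the Reformatsky–Claisen (zinc enolate Ireland–Claisen) rearrangement of allyl α-bromo esters, including α,α-disubstituted acids and cyclohexenyl esters. No ring is closed, since the step only joins the two halves. C9 is controlled by the C12–O bond, which stands pseudoaxial on the C14 face of the rigid bicycle, so that C10 is delivered to that same face of C9 (1,3-chirality transfer), most likely through a boat-like array that keeps C20 away from the C14 hydrogen. C10 is controlled by ring A: the allyl terminus should add anti to the vicinal C5–C6 bond, on the convex face of the cis-fused lactone, forming an equatorial bond on the conformer that has the C4 methyl equatorial, and because C10 is the ring carbon of an exocyclic ketene acetal its configuration depends only on the face attacked, the ketene acetal geometry merely deciding between chair and boat. The step therefore needs facial selectivity at both termini (secured at C9 by the inverted C12 ester and at C10 by the lactone fusion, the 1,3-related C4 methyl on the attacked face being the main risk) and rearrangement faster than protonation of the enolate (secured by anhydrous conditions, excess TMSCl and heating).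

Step 17
Reactants: 27 Claisen acid
Product: 29 C20 primary alcohol (methyl 19,20-dihydroxy-6,7-seco-ent-kaura-11,16-diene-6,7-dioate 6,19-lactone), via acyl imidazolide 28 (not isolated)
Conditions: 1,1'-carbonyldiimidazole (Im2CO), THF, rt to 40 °C; then NaBH4, H2O/THF, 0 °C; pH 7 work-up, used at once
Reagents that add atoms: none
Why: Chemoselective reduction of the only free carboxyl group through its acyl imidazolide, which aqueous NaBH4 reduces at 0 °C while the methyl ester and the γ-lactone survive, and since any borane is destroyed by water the two alkenes are not hydroborated.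

Step 18
Reactants: 29 C20 primary alcohol
Product: 32 C11,C20-diol (methyl 11,19,20-trihydroxy-6,7-seco-ent-kaur-16-ene-6,7-dioate 6,19-lactone), via hydridosilyl ether 30 (not isolated), via cyclic siloxane 31 (not isolated)
Conditions: HMe2SiCl, Et3N, CH2Cl2, 0 °C, filter and concentrate; then zerovalent platinum complex Pt2[(CH2=CHSiMe2)2O]3 (1 mol% Pt), toluene (0.01 M), 60 °C; then H2O2 (30% aq.), KF, KHCO3, THF/MeOH, rt
Reagents that add atoms: hydrogen peroxide, OO
Why: Silicon-tethered intramolecular hydrosilylation followed by Tamao oxidation, in which the Si–H group can reach only C11 (six-membered oxasilinane, exo mode) and adds syn across C11=C12 from the face on which C10 sits at C9, and oxidative C–Si cleavage with retention then gives the C11 alcohol cis to the C9–C10 bond, high dilution disfavouring intermolecular reaction at the exocyclic methylene.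

Step 19
Reactants: 32 C11,C20-diol
Product: 33 11-hydroxy-6,7-seco-ent-kaur-16-ene-6,19:7,20-diolide
Conditions: DBU (0.3 equiv), toluene, 80 °C
Reagents that add atoms: none
Why: Base-catalysed lactonisation (intramolecular transesterification), in which the C20 hydroxyl closes the six-membered lactone on the C7 ester with loss of methanol, whereas the equatorial C11 hydroxyl cannot reach C7 and any reversible acyl shift from the γ-lactone onto C20 is drained by the irreversible loss of methanol.

Step 20
Reactants: 33 11-hydroxy-6,7-seco-ent-kaur-16-ene-6,19:7,20-diolide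
Product: 34 11,15-dihydroxy-6,7-seco-ent-kaur-16-ene-6,19:7,20-diolide
Conditions: SeO2 (0.5 equiv), t-BuOOH (3 equiv), CH2Cl2, 0 °C to rt
Reagents that add atoms: tert-butyl hydroperoxide, CC(C)(C)OO (its oxygen is relayed by catalytic selenium dioxide, O=[Se]=O)
Why: Selenium dioxide allylic oxidation (ene reaction, then [2,3]-sigmatropic shift) of the exocyclic methylene at its only non-bridgehead allylic position C15, a reaction well established for ent-kaur-16-enes, the C15 configuration being of no consequence.

Step 21
Reactants: 34 11,15-dihydroxy-6,7-seco-ent-kaur-16-ene-6,19:7,20-diolide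
Product: 35 11-hydroxy-15-oxo-6,7-seco-ent-kaur-16-ene-6,19:7,20-diolide
Conditions: MnO2 (activated, excess), CH2Cl2, rt
Reagents that add atoms: none
Why: Chemoselective MnO2 oxidation of the allylic C15 alcohol to the exocyclic enone, the saturated secondary C11 alcohol not being oxidised by this reagent.

Step 22
Reactants: 35 11-hydroxy-15-oxo-6,7-seco-ent-kaur-16-ene-6,19:7,20-diolide
Product: 36 11-hydroxy-15-oxo-17-(4,4,5,5-tetramethyl-1,3,2-dioxaborolan-2-yl)-6,7-seco-ent-kaurane-6,19:7,20-diolide
Conditions: CuCl (5 mol%), NaOt-Bu (10 mol%), DPEphos (6 mol%), B2pin2 (1.2 equiv), MeOH (2 equiv), THF, 0 °C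
Reagents that add atoms: bis(pinacolato)diboron, CC1(C)OB(OC1(C)C)B1OC(C)(C)C(C)(C)O1
Why: Copper-catalysed conjugate borylation, in which a ligated Cu–Bpin species adds boron to the unhindered terminus C17 and methanol protonates the resulting enolate at C16 from the exo face (the side of the one-carbon C14 bridge), which turns the CH2B group towards ring C as the target requires.

Step 23
Reactants: 36 11-hydroxy-15-oxo-17-(4,4,5,5-tetramethyl-1,3,2-dioxaborolan-2-yl)-6,7-seco-ent-kaurane-6,19:7,20-diolide
Product: 37 CNP0555433.1 (11,17-dihydroxy-15-oxo-6,7-seco-ent-kaurane-6,19:7,20-diolide)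
Conditions: NaBO3·4H2O, THF/H2O, 0 °C to rt
Reagents that add atoms: sodium perborate, [Na+].[Na+].O[B-]1(O)OO[B-](O)(O)OO1
Why: Perborate oxidation of the primary alkylboronate (1,2-shift of C17 from boron to oxygen), mild enough that the β-hydroxy ketone should neither eliminate nor epimerise at C16.

**Compound list**

1 | benzoic acid | OC(=O)c1ccccc1 | starting material
2 | propargyl bromide (3-bromoprop-1-yne) | C#CCBr | starting material
3 | dilithium (cyclohexa-2,5-dien-1-ylidene)methanediolate (Birch dianion) | [Li+].[Li+].[O-]C([O-])=C1C=CCC=C1 | intermediate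
4 | 1-(prop-2-yn-1-yl)cyclohexa-2,5-diene-1-carboxylic acid | OC(=O)C1(CC#C)C=CCC=C1 | intermediate
5 | methyl 1-(prop-2-yn-1-yl)cyclohexa-2,5-diene-1-carboxylate | COC(=O)C1(CC#C)C=CCC=C1 | intermediate
6 | methyl 4-oxo-1-(prop-2-yn-1-yl)cyclohexa-2,5-diene-1-carboxylate | COC(=O)C1(CC#C)C=CC(=O)C=C1 | intermediate
7 | methyl (1R)-4-oxo-1-(prop-2-yn-1-yl)cyclohex-2-ene-1-carboxylate | COC(=O)[C@@]1(CC#C)CCC(=O)C=C1 | intermediate
8 | methyl (1R)-4-[(tert-butyldimethylsilyl)oxy]-1-(prop-2-yn-1-yl)cyclohexa-2,4-diene-1-carboxylate | COC(=O)[C@@]1(CC#C)CC=C(O[Si](C)(C)C(C)(C)C)C=C1 | intermediate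
9 | methyl (1R,5R)-6-methylidene-4-oxobicyclo[3.2.1]oct-2-ene-1-carboxylate | COC(=O)[C@@]12C[C@@H](C(=O)C=C1)C(=C)C2 | intermediate
10 | methyl (1R,4R,5R)-4-hydroxy-6-methylidenebicyclo[3.2.1]oct-2-ene-1-carboxylate (OH on the side of the two-carbon bridge) | COC(=O)[C@@]12C[C@@H]([C@H](O)C=C1)C(=C)C2 | intermediate
11 | citraconic anhydride (3-methylfuran-2,5-dione) | CC1=CC(=O)OC1=O | starting material
12 | methyl (2E)-penta-2,4-dienoate | COC(=O)/C=C/C=C | starting material
13 | methyl rac-(3aS,4S,7aR)-7a-methyl-1,3-dioxo-1,3,3a,4,7,7a-hexahydro-2-benzofuran-4-carboxylate (racemic; the enantiomer carried on is drawn) | C[C@@]12CC=C[C@H](C(=O)OC)[C@@H]1C(=O)OC2=O | intermediate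
14 | all-cis 6-(hydroxymethyl)-2-(methoxycarbonyl)-6-methylcyclohex-3-ene-1-carboxylic acid (racemic; drawn as for 13) | C[C@@]1(CO)CC=C[C@H](C(=O)OC)[C@@H]1C(O)=O | intermediate
15 | methyl rac-(3aS,4S,7aR)-7a-methyl-3-oxo-1,3,3a,4,7,7a-hexahydro-2-benzofuran-4-carboxylate (racemic; drawn as for 13) | C[C@@]12CC=C[C@H](C(=O)OC)[C@@H]1C(=O)OC2 | intermediate
16 | methyl rac-(3aS,4S,7aR)-7a-methyl-3-oxooctahydro-2-benzofuran-4-carboxylate (racemic; drawn as for 13) | C[C@@]12CCC[C@H](C(=O)OC)[C@@H]1C(=O)OC2 | intermediate
17 | rac-(3aS,4S,7aR)-7a-methyl-3-oxooctahydro-2-benzofuran-4-carboxylic acid (racemic; drawn as for 13) | C[C@@]12CCC[C@H](C(=O)O)[C@@H]1C(=O)OC2 | intermediate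
18 | 1-phenylethanaminium (3aS,4S,7aR)-7a-methyl-3-oxooctahydro-2-benzofuran-4-carboxylate (configuration of the amine not encoded in the SMILES, here or in step 12) | C[C@@]12CCC[C@H](C(=O)[O-])[C@@H]1C(=O)OC2.CC([NH3+])c1ccccc1 | intermediate
19 | (3aS,4S,7aR)-7a-methyl-3-oxooctahydro-2-benzofuran-4-carboxylic acid (single enantiomer) | C[C@@]12CCC[C@H](C(=O)O)[C@@H]1C(=O)OC2 | intermediate
20 | (3aS,4S,7aR)-7a-methyl-3-oxooctahydro-2-benzofuran-4-carbonyl chloride | C[C@@]12CCC[C@H](C(=O)Cl)[C@@H]1C(=O)OC2 | intermediate
21 | (3aS,7aR)-4-bromo-7a-methyl-3-oxooctahydro-2-benzofuran-4-carbonyl chloride (both C10 epimers) | C[C@@]12CCCC(Br)(C(=O)Cl)[C@@H]1C(=O)OC2 | intermediate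
22 | (3aS,7aR)-4-bromo-7a-methyl-3-oxooctahydro-2-benzofuran-4-carboxylic acid (both C10 epimers) | C[C@@]12CCCC(Br)(C(=O)O)[C@@H]1C(=O)OC2 | intermediate
23 | methyl (1R,4S,5R)-4-{[(3aS,7aR)-4-bromo-7a-methyl-3-oxooctahydro-2-benzofuran-4-carbonyl]oxy}-6-methylidenebicyclo[3.2.1]oct-2-ene-1-carboxylate (ester oxygen on the C14 face) | COC(=O)[C@@]12C[C@@H]([C@@H](OC(=O)C3(Br)CCC[C@@]4(C)COC(=O)[C@@H]34)C=C1)C(=C)C2 | intermediate
24 | bromozinc enolate of 23 (C10=C20, O–ZnBr) | COC(=O)[C@@]12C[C@@H]([C@@H](OC(O[Zn]Br)=C3CCC[C@@]4(C)COC(=O)[C@@H]34)C=C1)C(=C)C2 | intermediate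
25 | trimethylsilyl ketene acetal of 23 (C10=C20, geometry not fixed) | COC(=O)[C@@]12C[C@@H]([C@@H](OC(O[Si](C)(C)C)=C3CCC[C@@]4(C)COC(=O)[C@@H]34)C=C1)C(=C)C2 | intermediate
26 | trimethylsilyl ester of acid 27 | C[C@@]12CCC[C@@](C(=O)O[Si](C)(C)C)([C@@H]3C=C[C@@H]4C[C@@]3(C(=O)OC)CC4=C)[C@@H]1C(=O)OC2 | intermediate
27 | Claisen acid: 7-methyl hydrogen 19-hydroxy-6,7-seco-ent-kaura-11,16-diene-6,7,20-trioate 6,19-lactone (C9–C10 bond on the C14 face of ring C; C20 carboxyl cis to C6 on ring A) | C[C@@]12CCC[C@@](C(=O)O)([C@@H]3C=C[C@@H]4C[C@@]3(C(=O)OC)CC4=C)[C@@H]1C(=O)OC2 | intermediate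
28 | C20 acyl imidazolide of 27 | C[C@@]12CCC[C@@](C(=O)n5ccnc5)([C@@H]3C=C[C@@H]4C[C@@]3(C(=O)OC)CC4=C)[C@@H]1C(=O)OC2 | intermediate
29 | methyl 19,20-dihydroxy-6,7-seco-ent-kaura-11,16-diene-6,7-dioate 6,19-lactone (C20 primary alcohol) | C[C@@]12CCC[C@@](CO)([C@@H]3C=C[C@@H]4C[C@@]3(C(=O)OC)CC4=C)[C@@H]1C(=O)OC2 | intermediate
30 | 20-O-(dimethylsilyl) ether of 29 (Si–H) | C[C@@]12CCC[C@@](CO[SiH](C)C)([C@@H]3C=C[C@@H]4C[C@@]3(C(=O)OC)CC4=C)[C@@H]1C(=O)OC2 | intermediate
31 | cyclic siloxane: C20–O–SiMe2–C11 oxasilinane (Si on C11 cis to C10, C12 saturated) | C[C@@]12CCC[C@]3(CO[Si](C)(C)[C@@H]4C[C@@H]5C[C@@]([C@@H]43)(C(=O)OC)CC5=C)[C@@H]1C(=O)OC2 | intermediate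
32 | methyl 11,19,20-trihydroxy-6,7-seco-ent-kaur-16-ene-6,7-dioate 6,19-lactone (C11–OH cis to the C9–C10 bond) | C[C@@]12CCC[C@@](CO)([C@@H]3[C@H](O)C[C@@H]4C[C@@]3(C(=O)OC)CC4=C)[C@@H]1C(=O)OC2 | intermediate
33 | 11-hydroxy-6,7-seco-ent-kaur-16-ene-6,19:7,20-diolide | C[C@@]12CCC[C@]3(COC(=O)[C@@]45C[C@@H](C[C@@H](O)[C@H]43)C(=C)C5)[C@@H]1C(=O)OC2 | intermediate
34 | 11,15-dihydroxy-6,7-seco-ent-kaur-16-ene-6,19:7,20-diolide (C15 configuration not fixed) | C[C@@]12CCC[C@]3(COC(=O)[C@@]45C[C@@H](C[C@@H](O)[C@H]43)C(=C)C5O)[C@@H]1C(=O)OC2 | intermediate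
35 | 11-hydroxy-15-oxo-6,7-seco-ent-kaur-16-ene-6,19:7,20-diolide | C[C@@]12CCC[C@]3(COC(=O)[C@@]45C[C@@H](C[C@@H](O)[C@H]43)C(=C)C5=O)[C@@H]1C(=O)OC2 | intermediate
36 | 11-hydroxy-15-oxo-17-(4,4,5,5-tetramethyl-1,3,2-dioxaborolan-2-yl)-6,7-seco-ent-kaurane-6,19:7,20-diolide (C16–H on the C14 face) | C[C@@]12CCC[C@]3(COC(=O)[C@@]45C[C@@H](C[C@@H](O)[C@H]43)[C@@H](CB6OC(C)(C)C(C)(C)O6)C5=O)[C@@H]1C(=O)OC2 | intermediate
37 | CNP0555433.1: 11,17-dihydroxy-15-oxo-6,7-seco-ent-kaurane-6,19:7,20-diolide | C[C@@]12CCC[C@]3(COC(=O)[C@@]45C[C@@H](C[C@@H](O)[C@H]43)[C@@H](CO)C5=O)[C@@H]1C(=O)OC2 | target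

**Step count**

Total: 23 steps. Longest linear sequence: 16 steps (steps 1–7, then 15–23; the ring-A branch, steps 8–14 then 15–23, is equally long).

**Steps most likely to fail**

Step 16. Facial selectivity at C10 may be poor, because the C4 methyl lies 1,3 to C10 on the face that must be attacked. The zinc enolate may also be protonated before the congested [3,3] shift takes place. The fallback sets out from acid 19 and alcohol 10 and comes back at acid 27. Mitsunobu coupling of 19 with 10 (PPh3, DIAD, THF) gives the bromine-free allyl ester F1. This is rearranged by a base-mediated Ireland–Claisen reaction (KN(SiMe3)2, 2.2 equiv, TMSCl, THF or THF/DMPU, −78 to 65 °C). Both the ester and the lactone are silylated as ketene acetals, but only the allyl ester can rearrange. The lactone ketene acetal is hydrolysed on acidic work-up, with reprotonation of C5 from the convex face to restore the cis-fused lactone, which gives 27. In this variant the ketene acetal geometry can be steered by the solvent, which changes the chair/boat pairing and gives a second handle on the C10 face.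

Step 18. Delivery of silicon to the hindered cis-alkene through a six-membered ring may be slow. Platinum could then isomerise the exocyclic methylene or hydrosilylate it intermolecularly. The fallback sets out from acid 27 and comes back at bis-lactone 33.
- Iodolactonisation (I2, NaHCO3, THF/H2O) gives iodolactone F2, with the C20 carboxyl oxygen on C11 cis to C10 and iodine trans at C12.
- Bu3SnH/AIBN at high stannane concentration (to outrun homoallyl radical rearrangement) removes iodine and gives lactone F3.
- Lithium iodide in pyridine at reflux cleaves the methyl ester to the C7 acid F4.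
- As its lithium carboxylate (LiOt-Bu, 1 equiv) the C7 carboxyl is inert to LiBH4, which reduces both γ-lactones. Acidification then closes the C7–O–C20 δ-lactone and gives triol F5.
- TEMPO/PhI(OAc)2 oxidises the less hindered primary C6 alcohol, and then the lactol, to the C6,C19 γ-lactone, leaving the secondary C11 hydroxyl and giving 33.

Step 15. Displacement at the hindered C12 carbinol by the bulky tertiary bromo acid may not occur, or the tertiary bromide may be lost to the phosphine. The fallback sets out from alcohol 10 and bromo acyl chloride 21 and comes back at ester 23. Mitsunobu inversion of 10 with 4-nitrobenzoic acid gives the inverted 4-nitrobenzoate F6. Methanolysis (K2CO3, MeOH) gives the epimeric alcohol F7, with its hydroxyl on the C14 face. Acylation of F7 with 21 (pyridine, DMAP, CH2Cl2) proceeds with retention and gives 23.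

**Further compounds**

F1 | step 16 | methyl (1R,4S,5R)-4-{[(3aS,4S,7aR)-7a-methyl-3-oxooctahydro-2-benzofuran-4-carbonyl]oxy}-6-methylidenebicyclo[3.2.1]oct-2-ene-1-carboxylate | COC(=O)[C@@]12C[C@@H]([C@@H](OC(=O)[C@H]3CCC[C@@]4(C)COC(=O)[C@@H]34)C=C1)C(=C)C2
F2 | step 18 | iodolactone: 12-iodo 20,11-lactone of acid 27 (O on C11 cis to C10, I trans) | C[C@@]12CCC[C@]3(C(=O)O[C@@H]4[C@@H](I)[C@@H]5C[C@@]([C@@H]43)(C(=O)OC)CC5=C)[C@@H]1C(=O)OC2
F3 | step 18 | deiodinated 20,11-lactone methyl ester | C[C@@]12CCC[C@]3(C(=O)O[C@@H]4C[C@@H]5C[C@@]([C@@H]43)(C(=O)OC)CC5=C)[C@@H]1C(=O)OC2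
F4 | step 18 | 20,11-lactone C7 carboxylic acid | C[C@@]12CCC[C@]3(C(=O)O[C@@H]4C[C@@H]5C[C@@]([C@@H]43)(C(=O)O)CC5=C)[C@@H]1C(=O)OC2
F5 | step 18 | 6,11,19-trihydroxy-6,7-seco-ent-kaur-16-en-7,20-olide | C[C@@]1(CO)CCC[C@]2(COC(=O)[C@@]34C[C@@H](C[C@@H](O)[C@H]32)C(=C)C4)[C@@H]1CO
F6 | step 15 | methyl (1R,4S,5R)-6-methylidene-4-[(4-nitrobenzoyl)oxy]bicyclo[3.2.1]oct-2-ene-1-carboxylate | COC(=O)[C@@]12C[C@@H]([C@@H](OC(=O)c3ccc(cc3)[N+](=O)[O-])C=C1)C(=C)C2
F7 | step 15 | methyl (1R,4S,5R)-4-hydroxy-6-methylidenebicyclo[3.2.1]oct-2-ene-1-carboxylate | COC(=O)[C@@]12C[C@@H]([C@@H](O)C=C1)C(=C)C2
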